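The runs were generated by integration with made-up constants, noise included.

Choose the D charge by multiplying it by the fraction of D gone, then read Z for that delivery off Wednesday's run.

| flask | X | D | remark | time | volume of the second phase over the first |
|---|---|---|---|---|---|
| Wednesday's | 0.16 M | 0.46 M | run made earlier |  |  |
| grey | 0.16 M | 0.300 M |  | 3.0 h | 2.0 |
| violet | 0.16 M | 0.144 M |  | 3.0 h | 2.0 |
| blue | 0.16 M | 0.100 M |  | 3.0 h | 2.0 |
| teal | 0.16 M | 0.0800 M |  | 3.0 h | 2.0 |

- Wednesday's (time / min: Z / %, X / %): 8.00: 9.5, 89.4; 25.0: 30.4, 63.6; 40.0: 41.7, 48.9; 60.0: 51.6, 31.7; 90.0: 53.7, 14.3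

(scatter of a reading: 1 percentage point)

- in the second phase: D; everything else is in the first
- charges count per volume of the first phase; a concentration in a rate is the amount of a species over the volume of its own phase; every rate counts per litre of the first phase
- the numbers in the tables scatter by 1 percentage point (one standard deviation)
- candidate steps: J <-> D; X + J -> Z; J + Z -> G; 2 J -> E; X -> Q; X <-> L
- the earlier runs hold the two phases in the same ratio of volumes as the flask asked about

1. ranking by amount of Z, in percent of the X charged, from high to low, at 3.0 h (grey / violet / blue / teal)
2. the same order at 25 h (grey / violet / blue / teal)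
3. the amount of Z, in percent of the X charged of the flask you put first, at 3.0 h
4. the amount of Z, in percent of the X charged of the flask you put last, at 3.0 h

I want the charge for the next run, so I need the J each flask has received per X charged, which I call the delivery. In Wednesday's flask the last reading has X at 14.3% and Z at 53.7%. What left X and is not Z I count as G, at two J per X, so the delivery stands at 118%. D was charged at 288% of X, which leaves a fraction 59.1% of D at 90.0 min. I treat this loss as a pseudo-first-order decay, so D falls at 0.00585 min⁻¹: the transfer constant, minus the logarithm of the fraction of D left, per unit time.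

That fraction has no charge in it, so at 3.0 h I reckon 34.9% left for grey, violet, blue and teal. Their deliveries are 122%, 58.6%, 40.7% and 32.6%. The steps X + J and J + Z both go with the first power of J, so their ratio has no J in it, and I expect Z to follow delivery, not the clock. Wednesday's readings are then the curve. Violet sits near Wednesday's delivery of 60.5%, where Z read 41.7%. Teal lies between Wednesday's deliveries of 11.7% and 42.4%, which gives me 23.7% of Z. Grey lies just past the last reading. At 25 h grey's delivery reaches 187%, far beyond Wednesday's curve, while violet's 90.0% stays inside it. So I would charge grey for a short run and violet for a long one.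

The forecast says grey > violet > blue > teal at 3.0 h, with 51% and 25%, which puts grey lower and teal higher than my reading of the curve, and violet > blue > teal > grey at 25 h. Its ground: “J stays at a low steady state and supply from the second phase limits the rate”.

The flasks give grey > violet > blue > teal at 3.0 h, from 49.4% to 27.1%, and violet > blue > teal > grey at 25 h, with violet at 49.0% and grey at 8.69%. Grey holds 37.5% of its D at 3.0 h, against my 34.9%.

    J ⇌ D, rate k1*([J] - [D]/K1) per volume of the first phase (partition coefficient = 1.20, kL = 2.30 × 10⁻⁴ s⁻¹)
    X + J → Z (k = 0.0530 M⁻¹ s⁻¹)
    J + Z → G (k = 0.0190 M⁻¹ s⁻¹)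
    2 J → E (k = 2.20 × 10⁻⁴ M⁻¹ s⁻¹)
    X → Q (k = 4.20 × 10⁻⁷ s⁻¹)
    X ⇌ L (K = 0.540, k = 2.50 × 10⁻⁵ s⁻¹)

Grey read at 2.0 h is the neighbour. The transfer constant leaves 49.6% of D there, and the flask holds 51.6%. The delivery comes to 94.6%, between Wednesday's 85.0% and 118%, where Z read 51.6% and 53.7%. That flask stands at 52.0% of Z.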